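**Retrosynthetic overview**
- The 1,10-oxirane is made last by hydroxyl-guided peracid epoxidation of a Z,Z-triene lactone. The C8 side chain comes from esterification with (2R,3R)-epoxyangelic acid, itself made from angelic acid by Sharpless epoxidation.
- The ten-membered ring is closed at C7–C8: a ketyl radical from a C8 aldehyde adds to C7 of a 3-(acetoxymethyl)butenolide and acetate is expelled. This one step sets C7, C8 and the exocyclic methylene.
- The butenolide acceptor comes from a saturated lactone (selenation, hydroxymethylation, selenoxide elimination). The open chain comes from a C3–C4 Ni/Cr coupling of a Z-vinyl iodide with a Z-β,γ-unsaturated aldehyde.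
- The Z-vinyl iodide comes from (S)-5-(hydroxymethyl)butyrolactone, which carries C6 (Stork–Zhao olefination). The aldehyde comes from p-cresol (Birch reduction and ozonolysis fix the Z-C1=C10 olefin).
- Ring order: γ-lactone (chiral pool), then butenolide, then the ten-membered carbocycle (radical closure), then the ring oxirane; the ester oxirane arrives preformed.

Assumption: the SMILES is read as 1R,3S,6R,7R,8R,10S with a 4Z olefin, a cis (Z-derived) 1,10-epoxide and a (2R,3R)-epoxyangelate; germacrane numbering (ring C1–C10, lactone carbonyl C12 on O–C6, methylene C13) is used for the macrocycles.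

**Route**

Step 1
Reactants: 1 4-methylphenol
Product: 2 1-methoxy-4-methylbenzene
Conditions: MeI, K2CO3, acetone, reflux
Reagents that add atoms: iodomethane CI
Why: Williamson ether synthesis of the phenoxide; no stereocentre is involved.

Step 2
Reactants: 2 1-methoxy-4-methylbenzene
Product: 3 1-methoxy-4-methylcyclohexa-1,4-diene
Conditions: Li, liquid NH3, THF, t-BuOH, −78 to −33 °C
Reagents that add atoms: none
Why: Birch reduction leaves both donor substituents on sp2 carbons of the 1,4-diene, and the ring locks the future C1=C10 olefin as Z.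

Step 3
Reactants: 3 1-methoxy-4-methylcyclohexa-1,4-diene
Product: 5 methyl (3Z)-6,6-dimethoxy-4-methylhex-3-enoate, via methyl (3Z)-4-methyl-6-oxohex-3-enoate 4 (not isolated)
Conditions: O3 (1.0 equiv), CH2Cl2/MeOH, −78 °C; Me2S; then p-TsOH (cat.), MeOH, rt
Reagents that add atoms: ozone [O-][O+]=O; methanol CO
Why: Chemoselective ozonolysis of the electron-rich enol-ether double bond gives ester and aldehyde with the ring-derived Z geometry kept; the aldehyde is acetalised in the same pot.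

Step 4
Reactants: 5 methyl (3Z)-6,6-dimethoxy-4-methylhex-3-enoate
Product: 6 (3Z)-6,6-dimethoxy-4-methylhex-3-enal
Conditions: i-Bu2AlH (1.05 equiv), CH2Cl2, −78 °C; aqueous potassium sodium tartrate
Reagents that add atoms: none
Why: Partial ester reduction stops at the tetrahedral aluminate at −78 °C; the β,γ-unsaturated aldehyde is used at once so the olefin does not move into conjugation.

Step 5
Reactants: 7 (5S)-5-(hydroxymethyl)oxolan-2-one
Product: 8 (2S)-5-oxooxolane-2-carbaldehyde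
Conditions: Dess–Martin periodinane, NaHCO3, CH2Cl2, 0 °C to rt; used crude
Reagents that add atoms: none
Why: Dess–Martin oxidation is neutral and does not epimerise the α-oxygenated centre that becomes C6.

Step 6
Reactants: 8 (2S)-5-oxooxolane-2-carbaldehyde
Product: 9 (5S)-5-[(1Z)-2-iodoprop-1-en-1-yl]oxolan-2-one
Conditions: [Ph3PEt]I, n-BuLi, THF, 0 °C; iodine, −78 °C; NaN(SiMe3)2, −20 °C; then 8, −78 °C to rt
Reagents that add atoms: ethyltriphenylphosphonium iodide CC[P+](c1ccccc1)(c1ccccc1)c1ccccc1.[I-]; iodine [I][I]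
Why: Stork–Zhao olefination (Wittig reaction of the α-iodo ylide) gives the Z-vinyl iodide under kinetic control, with iodine cis to the lactone carbon, which fixes the 4Z olefin.

Step 7
Reactants: 9 (5S)-5-[(1Z)-2-iodoprop-1-en-1-yl]oxolan-2-one; 6 (3Z)-6,6-dimethoxy-4-methylhex-3-enal
Product: 10 (5S)-5-[(1Z,3S,5Z)-3-hydroxy-8,8-dimethoxy-2,6-dimethylocta-1,5-dien-1-yl]oxolan-2-one
Conditions: CrCl2 (3 equiv), NiCl2 (0.05 equiv), Kishi sulfonamide ligand N-[2-((4R)-4-isopropyl-4,5-dihydrooxazol-2-yl)-6-methylphenyl]methanesulfonamide (3.3 equiv), Et3N (3.3 equiv), THF, rt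
Reagents that add atoms: none
Why: Nozaki–Hiyama–Kishi coupling keeps the alkenyl geometry and tolerates lactone and acetal; the chiral sulfonamide–chromium complex directs addition to the Re face of aldehyde 6, giving 3S (the ligand antipode would give 3R).

Step 8
Reactants: 10 (5S)-5-[(1Z,3S,5Z)-3-hydroxy-8,8-dimethoxy-2,6-dimethylocta-1,5-dien-1-yl]oxolan-2-one
Product: 11 (5S)-5-[(1Z,3S,5Z)-3-(tert-butyldimethylsilyloxy)-8,8-dimethoxy-2,6-dimethylocta-1,5-dien-1-yl]oxolan-2-one
Conditions: TBSCl, imidazole, DMAP (cat.), DMF, rt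
Reagents that add atoms: tert-butyldimethylsilyl chloride CC(C)(C)[Si](C)(C)Cl
Why: Silylation under non-Lewis-acidic conditions leaves the dimethyl acetal intact and marks C3–OH so that C8–OH can later be acylated alone.

Step 9
Reactants: 11 (5S)-5-[(1Z,3S,5Z)-3-(tert-butyldimethylsilyloxy)-8,8-dimethoxy-2,6-dimethylocta-1,5-dien-1-yl]oxolan-2-one
Product: 14 [(5S)-5-[(1Z,3S,5Z)-3-(tert-butyldimethylsilyloxy)-8,8-dimethoxy-2,6-dimethylocta-1,5-dien-1-yl]-2-oxo-3-(phenylselanyl)oxolan-3-yl]methyl acetate (C3 epimers), via α-phenylselanyl lactone 12 (not isolated), via hydroxymethyl selenide alkoxide 13 (not isolated)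
Conditions: LiN(i-Pr)2 (1.05 equiv), THF, −78 °C; PhSeBr (1.05 equiv); LiN(i-Pr)2 (1.1 equiv); CH2O (gas), −78 to −40 °C; Ac2O, −78 to 0 °C
Reagents that add atoms: phenylselanyl bromide Br[Se]c1ccccc1; formaldehyde C=O; acetic anhydride CC(=O)OC(C)=O
Why: Lactone enolate selenenylation, then aldol of the more acidic α-seleno enolate with formaldehyde and O-acetylation of the aldolate; the new quaternary centre is a mixture that is erased in step 10.

Step 10
Reactants: 14 [(5S)-5-[(1Z,3S,5Z)-3-(tert-butyldimethylsilyloxy)-8,8-dimethoxy-2,6-dimethylocta-1,5-dien-1-yl]-2-oxo-3-(phenylselanyl)oxolan-3-yl]methyl acetate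
Product: 16 [(5R)-5-[(1Z,3S,5Z)-3-(tert-butyldimethylsilyloxy)-8,8-dimethoxy-2,6-dimethylocta-1,5-dien-1-yl]-2-oxo-2,5-dihydrofuran-3-yl]methyl acetate, via selenoxide 15 (not isolated)
Conditions: NaIO4, NaHCO3, THF/MeOH/H2O, 0 °C to rt
Reagents that add atoms: none
Why: Selenoxide syn-elimination goes toward the ring C7–H (away from the oxygen-bearing CH2) to give the conjugated butenolide; periodate is used so that no peracid forms and the trisubstituted olefins survive (C6 is untouched; its label changes from S to R only through CIP priorities).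

Step 11
Reactants: 16 [(5R)-5-[(1Z,3S,5Z)-3-(tert-butyldimethylsilyloxy)-8,8-dimethoxy-2,6-dimethylocta-1,5-dien-1-yl]-2-oxo-2,5-dihydrofuran-3-yl]methyl acetate
Product: 17 [(5R)-5-[(1Z,3S,5Z)-3-(tert-butyldimethylsilyloxy)-2,6-dimethyl-8-oxoocta-1,5-dien-1-yl]-2-oxo-2,5-dihydrofuran-3-yl]methyl acetate
Conditions: LiBF4, MeCN/H2O (98:2), rt; used at once
Reagents that add atoms: water O
Why: Mild Lewis-acid hydrolysis of the dimethyl acetal spares the silyl ether, the allylic acetate and the base-sensitive butenolide.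

Step 12
Reactants: 17 [(5R)-5-[(1Z,3S,5Z)-3-(tert-butyldimethylsilyloxy)-2,6-dimethyl-8-oxoocta-1,5-dien-1-yl]-2-oxo-2,5-dihydrofuran-3-yl]methyl acetate
Product: 18 (3S,6R,7R,8R)-3-(tert-butyldimethylsilyloxy)-8-hydroxygermacra-1(10)Z,4Z,11(13)-trien-12,6-olide
Conditions: SmI2 (2.5 equiv), THF (1 mM final), −78 °C, 17 added over 6 h, then to −20 °C; aqueous NaHCO3
Reagents that add atoms: none
Why: Proposed new method: electron transfer from divalent samarium to the aldehyde gives a ketyl radical that adds 10-exo to C7 of the electron-poor butenolide (the two Z olefins fold the chain); the α-lactone radical is then reduced to a trivalent samarium enolate that expels acetate to give the exocyclic methylene; C8 should add anti to the C5 substituent on C6 (trans lactone, 7R), and samarium bridging of the ketyl oxygen and the lactone carbonyl with the tether on the C6 side should give 8R; the closest known reactions are the SmI2 ketyl–olefin cyclisation onto enoates and radical addition–β-elimination allylation.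

Step 13
Reactants: 19 (2Z)-2-methylbut-2-enoic acid (angelic acid)
Product: 20 (2Z)-2-methylbut-2-en-1-ol
Conditions: LiAlH4, Et2O, 0 °C to rt
Reagents that add atoms: none
Why: Hydride reduction of the acid proceeds 1,2 and leaves the Z olefin unchanged.

Step 14
Reactants: 20 (2Z)-2-methylbut-2-en-1-ol
Product: 21 [(2S,3R)-2,3-dimethyloxiran-2-yl]methanol
Conditions: Ti(OiPr)4 (10 mol%), L-(+)-diethyl tartrate (12 mol%), t-BuOOH, 4 Å sieves, CH2Cl2, −20 °C
Reagents that add atoms: tert-butyl hydroperoxide CC(C)(C)OO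
Why: Sharpless asymmetric epoxidation; with the L-tartrate the oxygen is delivered to the face given by the Sharpless mnemonic, setting both oxirane centres (2S,3R).

Step 15
Reactants: 21 [(2S,3R)-2,3-dimethyloxiran-2-yl]methanol
Product: 22 (2R,3R)-2,3-dimethyloxirane-2-carboxylic acid
Conditions: RuCl3 hydrate (2 mol%), NaIO4 (3 equiv), CCl4/MeCN/H2O, rt
Reagents that add atoms: water O
Why: Sharpless RuO4 oxidation takes the primary alcohol to the acid without touching the oxirane (C2 is spatially unchanged; its label changes to R by priority).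

Step 16
Reactants: 22 (2R,3R)-2,3-dimethyloxirane-2-carboxylic acid; 18 (3S,6R,7R,8R)-3-(tert-butyldimethylsilyloxy)-8-hydroxygermacra-1(10)Z,4Z,11(13)-trien-12,6-olide
Product: 24 (3S,6R,7R,8R)-3-(tert-butyldimethylsilyloxy)-8-[(2R,3R)-2,3-dimethyloxirane-2-carbonyloxy]germacra-1(10)Z,4Z,11(13)-trien-12,6-olide, via mixed anhydride 23 (not isolated)
Conditions: 22, 2,4,6-trichlorobenzoyl chloride, Et3N, THF, rt; then 18, DMAP, toluene, rt
Reagents that add atoms: none
Why: Yamaguchi esterification acylates the only free hydroxyl with retention at C8.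

Step 17
Reactants: 24 (3S,6R,7R,8R)-3-(tert-butyldimethylsilyloxy)-8-[(2R,3R)-2,3-dimethyloxirane-2-carbonyloxy]germacra-1(10)Z,4Z,11(13)-trien-12,6-olide
Product: 25 (3S,6R,7R,8R)-3-hydroxy-8-[(2R,3R)-2,3-dimethyloxirane-2-carbonyloxy]germacra-1(10)Z,4Z,11(13)-trien-12,6-olide
Conditions: HF·pyridine, pyridine, THF, 0 °C to rt
Reagents that add atoms: none
Why: Fluoride cleavage of the silyl ether is done before the acid-labile ring oxirane exists; the deactivated α,β-epoxy ester and the methylene lactone tolerate buffered HF.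

Step 18
Reactants: 25 (3S,6R,7R,8R)-3-hydroxy-8-[(2R,3R)-2,3-dimethyloxirane-2-carbonyloxy]germacra-1(10)Z,4Z,11(13)-trien-12,6-olide
Product: 26 (1R,3S,6R,7R,8R,10S)-1,10-epoxy-3-hydroxy-8-[(2R,3R)-2,3-dimethyloxirane-2-carbonyloxy]germacra-4Z,11(13)-dien-12,6-olide (CNP0268255.3)
Conditions: mCPBA (1.1 equiv), NaHCO3, CH2Cl2, −20 to 0 °C
Reagents that add atoms: 3-chloroperoxybenzoic acid OOC(=O)c1cccc(Cl)c1
Why: Prilezhaev epoxidation attacks only the electron-rich C1=C10 olefin (C4=C5 carries two allylic C–O bonds, C11=C13 is conjugated) and is stereospecific for the cis-oxirane; hydrogen-bonded delivery from the homoallylic C3–OH, which is 1,3-syn to the required oxygen, should give the 1R,10S face.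

**Compound list**
1 | 4-methylphenol (p-cresol) | Cc1ccc(O)cc1 | starting material
2 | 1-methoxy-4-methylbenzene | COc1ccc(C)cc1 | intermediate
3 | 1-methoxy-4-methylcyclohexa-1,4-diene | COC1=CCC(C)=CC1 | intermediate
4 | methyl (3Z)-4-methyl-6-oxohex-3-enoate | COC(=O)C/C=C(/C)\CC=O | intermediate
5 | methyl (3Z)-6,6-dimethoxy-4-methylhex-3-enoate | COC(=O)C/C=C(/C)\CC(OC)OC | intermediate
6 | (3Z)-6,6-dimethoxy-4-methylhex-3-enal | O=CC/C=C(/C)\CC(OC)OC | intermediate
7 | (5S)-5-(hydroxymethyl)oxolan-2-one | O=C1CC[C@@H](CO)O1 | starting material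
8 | (2S)-5-oxooxolane-2-carbaldehyde | O=C1CC[C@@H](C=O)O1 | intermediate
9 | (5S)-5-[(1Z)-2-iodoprop-1-en-1-yl]oxolan-2-one | O=C1CC[C@@H](/C=C(/C)I)O1 | intermediate
10 | (5S)-5-[(1Z,3S,5Z)-3-hydroxy-8,8-dimethoxy-2,6-dimethylocta-1,5-dien-1-yl]oxolan-2-one | O=C1CC[C@@H](/C=C(/C)[C@@H](O)C/C=C(/C)\CC(OC)OC)O1 | intermediate
11 | (5S)-5-[(1Z,3S,5Z)-3-(tert-butyldimethylsilyloxy)-8,8-dimethoxy-2,6-dimethylocta-1,5-dien-1-yl]oxolan-2-one | O=C1CC[C@@H](/C=C(/C)[C@@H](O[Si](C)(C)C(C)(C)C)C/C=C(/C)\CC(OC)OC)O1 | intermediate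
12 | (5S)-5-[(1Z,3S,5Z)-3-(tert-butyldimethylsilyloxy)-8,8-dimethoxy-2,6-dimethylocta-1,5-dien-1-yl]-3-(phenylselanyl)oxolan-2-one (C3 epimers) | O=C1C([Se]c2ccccc2)C[C@@H](/C=C(/C)[C@@H](O[Si](C)(C)C(C)(C)C)C/C=C(/C)\CC(OC)OC)O1 | intermediate
13 | (5S)-5-[(1Z,3S,5Z)-3-(tert-butyldimethylsilyloxy)-8,8-dimethoxy-2,6-dimethylocta-1,5-dien-1-yl]-3-(hydroxymethyl)-3-(phenylselanyl)oxolan-2-one (present as its lithium alkoxide; C3 epimers) | OCC1([Se]c2ccccc2)C[C@@H](/C=C(/C)[C@@H](O[Si](C)(C)C(C)(C)C)C/C=C(/C)\CC(OC)OC)OC1=O | intermediate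
14 | [(5S)-5-[(1Z,3S,5Z)-3-(tert-butyldimethylsilyloxy)-8,8-dimethoxy-2,6-dimethylocta-1,5-dien-1-yl]-2-oxo-3-(phenylselanyl)oxolan-3-yl]methyl acetate (C3 epimers) | CC(=O)OCC1([Se]c2ccccc2)C[C@@H](/C=C(/C)[C@@H](O[Si](C)(C)C(C)(C)C)C/C=C(/C)\CC(OC)OC)OC1=O | intermediate
15 | Se-oxide of 14 | CC(=O)OCC1([Se](=O)c2ccccc2)C[C@@H](/C=C(/C)[C@@H](O[Si](C)(C)C(C)(C)C)C/C=C(/C)\CC(OC)OC)OC1=O | intermediate
16 | [(5R)-5-[(1Z,3S,5Z)-3-(tert-butyldimethylsilyloxy)-8,8-dimethoxy-2,6-dimethylocta-1,5-dien-1-yl]-2-oxo-2,5-dihydrofuran-3-yl]methyl acetate | CC(=O)OCC1=C[C@@H](/C=C(/C)[C@@H](O[Si](C)(C)C(C)(C)C)C/C=C(/C)\CC(OC)OC)OC1=O | intermediate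
17 | [(5R)-5-[(1Z,3S,5Z)-3-(tert-butyldimethylsilyloxy)-2,6-dimethyl-8-oxoocta-1,5-dien-1-yl]-2-oxo-2,5-dihydrofuran-3-yl]methyl acetate | CC(=O)OCC1=C[C@@H](/C=C(/C)[C@@H](O[Si](C)(C)C(C)(C)C)C/C=C(/C)\CC=O)OC1=O | intermediate
18 | (3S,6R,7R,8R)-3-(tert-butyldimethylsilyloxy)-8-hydroxygermacra-1(10)Z,4Z,11(13)-trien-12,6-olide | C=C1C(=O)O[C@@H]2/C=C(/C)[C@@H](O[Si](C)(C)C(C)(C)C)C/C=C(/C)\C[C@@H](O)[C@@H]12 | intermediate
19 | (2Z)-2-methylbut-2-enoic acid (angelic acid) | C/C=C(/C)C(=O)O | starting material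
20 | (2Z)-2-methylbut-2-en-1-ol | C/C=C(/C)CO | intermediate
21 | [(2S,3R)-2,3-dimethyloxiran-2-yl]methanol | OC[C@]1(C)O[C@@H]1C | intermediate
22 | (2R,3R)-2,3-dimethyloxirane-2-carboxylic acid | OC(=O)[C@]1(C)O[C@@H]1C | intermediate
23 | (2R,3R)-2,3-dimethyloxirane-2-carboxylic 2,4,6-trichlorobenzoic anhydride | O=C(OC(=O)c1c(Cl)cc(Cl)cc1Cl)[C@]1(C)O[C@@H]1C | intermediate
24 | (3S,6R,7R,8R)-3-(tert-butyldimethylsilyloxy)-8-[(2R,3R)-2,3-dimethyloxirane-2-carbonyloxy]germacra-1(10)Z,4Z,11(13)-trien-12,6-olide | C=C1C(=O)O[C@@H]2/C=C(/C)[C@@H](O[Si](C)(C)C(C)(C)C)C/C=C(/C)\C[C@@H](OC(=O)[C@]3(C)O[C@@H]3C)[C@@H]12 | intermediate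
25 | (3S,6R,7R,8R)-3-hydroxy-8-[(2R,3R)-2,3-dimethyloxirane-2-carbonyloxy]germacra-1(10)Z,4Z,11(13)-trien-12,6-olide | C=C1C(=O)O[C@@H]2/C=C(/C)[C@@H](O)C/C=C(/C)\C[C@@H](OC(=O)[C@]3(C)O[C@@H]3C)[C@@H]12 | intermediate
26 | (1R,3S,6R,7R,8R,10S)-1,10-epoxy-3-hydroxy-8-[(2R,3R)-2,3-dimethyloxirane-2-carbonyloxy]germacra-4Z,11(13)-dien-12,6-olide | C=C1C(=O)O[C@@H]2/C=C(/C)[C@@H](O)C[C@H]3O[C@@]3(C)C[C@@H](OC(=O)[C@]3(C)O[C@@H]3C)[C@@H]12 | target

**Step count**
Total: 18 steps. Longest linear sequence: 13 steps (1–4, 7–12, 16–18).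

**Steps most likely to fail**

Step 12 (radical ring closure). The ketyl may be reduced or dimerise before it closes the ten-membered ring, and the methylene lactone formed can be over-reduced. The fallback sets out from 17 and returns at 18. A neutral chain process replaces electron transfer: Bu3SnH with AIBN, added slowly in benzene at 80 °C under high dilution, gives an O-stannyl ketyl radical that closes the same C7–C8 bond. The cyclised α-lactone radical takes hydrogen from the stannane, so the acetate is kept and the product is not exposed as an acrylate during the radical step; work-up gives (3S,6R,7R,8R,11RS)-13-acetoxy-3-(tert-butyldimethylsilyloxy)-8-hydroxygermacra-1(10)Z,4Z-dien-12,6-olide F1. DBU in CH2Cl2 then eliminates acetic acid to give 18.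

Step 18 (face and site of the last epoxidation). Peracid may attack the other face of C1=C10 or the C4=C5 olefin. The fallback sets out from 18 and returns at 26. The epoxidation is moved earlier and made hydroxyl-directed: with C3 still silylated, the free C8–OH is homoallylic to C1=C10 and 1,3-syn to the required oxygen. VO(acac)2 with t-BuOOH in CH2Cl2 gives (1R,3S,6R,7R,8R,10S)-1,10-epoxy-3-(tert-butyldimethylsilyloxy)-8-hydroxygermacra-4Z,11(13)-dien-12,6-olide F2. Yamaguchi esterification with 22 gives (1R,3S,6R,7R,8R,10S)-1,10-epoxy-3-(tert-butyldimethylsilyloxy)-8-[(2R,3R)-2,3-dimethyloxirane-2-carbonyloxy]germacra-4Z,11(13)-dien-12,6-olide F3. Bu4NF buffered with AcOH in THF then removes the silyl group without acid to give 26.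

Step 7 (C3 configuration in the Ni/Cr coupling). Ligand control over a hindered alkenyl iodide and a remote stereocentre may be weak or of the wrong sense. The fallback sets out from 9 and 6 and returns at 10. Ligand-free CrCl2/NiCl2 coupling in DMSO gives 10 together with its epimer (5S)-5-[(1Z,3R,5Z)-3-hydroxy-8,8-dimethoxy-2,6-dimethylocta-1,5-dien-1-yl]oxolan-2-one F4. Dess–Martin oxidation of the mixture gives the enone (5S)-5-[(1Z,5Z)-8,8-dimethoxy-2,6-dimethyl-3-oxoocta-1,5-dien-1-yl]oxolan-2-one F5. Reduction with (R)-2-methyl-CBS-oxazaborolidine and catecholborane at −78 °C (alkenyl as the large group) gives 10.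

**Further compounds**
F1 | step 12 | (3S,6R,7R,8R,11RS)-13-acetoxy-3-(tert-butyldimethylsilyloxy)-8-hydroxygermacra-1(10)Z,4Z-dien-12,6-olide | CC(=O)OCC1C(=O)O[C@@H]2/C=C(/C)[C@@H](O[Si](C)(C)C(C)(C)C)C/C=C(/C)\C[C@@H](O)[C@@H]12
F2 | step 18 | (1R,3S,6R,7R,8R,10S)-1,10-epoxy-3-(tert-butyldimethylsilyloxy)-8-hydroxygermacra-4Z,11(13)-dien-12,6-olide | C=C1C(=O)O[C@@H]2/C=C(/C)[C@@H](O[Si](C)(C)C(C)(C)C)C[C@H]3O[C@@]3(C)C[C@@H](O)[C@@H]12
F3 | step 18 | (1R,3S,6R,7R,8R,10S)-1,10-epoxy-3-(tert-butyldimethylsilyloxy)-8-[(2R,3R)-2,3-dimethyloxirane-2-carbonyloxy]germacra-4Z,11(13)-dien-12,6-olide | C=C1C(=O)O[C@@H]2/C=C(/C)[C@@H](O[Si](C)(C)C(C)(C)C)C[C@H]3O[C@@]3(C)C[C@@H](OC(=O)[C@]3(C)O[C@@H]3C)[C@@H]12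
F4 | step 7 | (5S)-5-[(1Z,3R,5Z)-3-hydroxy-8,8-dimethoxy-2,6-dimethylocta-1,5-dien-1-yl]oxolan-2-one | O=C1CC[C@@H](/C=C(/C)[C@H](O)C/C=C(/C)\CC(OC)OC)O1
F5 | step 7 | (5S)-5-[(1Z,5Z)-8,8-dimethoxy-2,6-dimethyl-3-oxoocta-1,5-dien-1-yl]oxolan-2-one | O=C1CC[C@@H](/C=C(/C)C(=O)C/C=C(/C)\CC(OC)OC)O1
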